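**Retrosynthetic overview**
- The target comes from the 11,12-alkene tetraacetate by a final α-face epoxidation of ring A.
- The ten-membered carbocycle and the γ-lactone are closed together from a ring-A-only precursor: CrCl2/NiCl2 coupling of the C6 alkenyl iodide with the C7 aldehyde, then the C7 alkoxide lactonizes onto the C19 ester.
- That precursor comes from a C2 aldehyde plus a C3–C6/C16 iodo-enyne (hydrozirconation/zinc addition builds the diene); the C7–C8–C17 array comes from a 2-acylthiazole and a propanoate aldol.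
- C9–C10 comes from an Ireland–Claisen rearrangement of a glycolate on a Wharton-transposed allylic alcohol; C1 and C14 come from (S)-carvone by α′-formylation, methylation and Criegee degradation of the isopropenyl group.
- Ring order: ring A (from carvone), then the ten-membered ring and the γ-lactone in one operation, then the epoxide.

Assumption: intermediates carry briarane numbering (C15 = CH3 on C1, C16 = CH2 on C5, C18 = CH3 on C17, C20 = CH3 on C11), α/β refer to ring A with β the face that carries C15, and a one-pot sequence counts as one step.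

**Route**

Step 1
Reactants: 1 (S)-(+)-carvone
Product: 2 (6Z)-6-(hydroxymethylidene)carvone
Conditions: LiN(i-Pr)2 (LDA), THF, −78 °C; HCO2Et, −78 → 0 °C; aq. HCl
Reagents that add atoms: ethyl formate, CCOC=O
Why: Kinetic α′-enolate formation and Claisen condensation with the formate (α-formylation) attach the future C2 to the future C1; the product is the hydrogen-bonded Z-enol, so no new stereocentre arises yet.

Step 2
Reactants: 2 (6Z)-6-(hydroxymethylidene)carvone
Product: 3 1,3-dimethyl-2-oxo-6-(prop-1-en-2-yl)cyclohex-3-ene-1-carbaldehyde (new methyl trans to isopropenyl)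
Conditions: MeI, K2CO3, acetone, 45 °C
Reagents that add atoms: iodomethane, CI
Why: C-alkylation of the α-formyl ketone enolate (a vinylogous acid) occurs anti to the neighbouring isopropenyl group, which sets quaternary C1 with C15 trans and the formyl carbon cis to the future C14 substituent.

Step 3
Reactants: 3 keto aldehyde
Product: 4 dimethyl acetal of 3
Conditions: HC(OMe)3, MeOH, CSA (cat.), rt
Reagents that add atoms: trimethyl orthoformate, COC(OC)OC
Why: Acid-catalysed acetalization is selective for the aldehyde because the ketone is conjugated and flanked by the quaternary carbon; no stereocentre is touched.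

Step 4
Reactants: 4 dimethyl acetal
Product: 6 5-acetoxy-6-(dimethoxymethyl)-2,6-dimethylcyclohex-2-en-1-one (14α-acetate), via α-methoxy hydroperoxide 5 (not isolated)
Conditions: O3, CH2Cl2–MeOH, NaHCO3, −78 °C; then Ac2O, Et3N, DMAP (cat.), 0 → 40 °C
Reagents that add atoms: ozone, [O-][O+]=O; methanol, CO
Why: Ozonolysis attacks only the electron-rich isopropenyl group, and the Criegee rearrangement of the derived peracetate moves the ring carbon from carbon to oxygen with retention, giving the 14α-acetate.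

Step 5
Reactants: 6 enone acetate
Product: 7 11β,12β-epoxy ketone
Conditions: t-BuOOH, DBU, CH2Cl2, rt
Reagents that add atoms: tert-butyl hydroperoxide, CC(C)(C)OO
Why: Weitz–Scheffer nucleophilic epoxidation; the peroxide anion adds axially to C12 anti to the 14-acetoxy group, as in carvone, giving the β-epoxide.

Step 6
Reactants: 7 epoxy ketone
Product: 9 5-acetoxy-4-(dimethoxymethyl)-2,4-dimethylcyclohex-2-en-1-ol (12β-OH), via epoxy hydrazone 8 (not isolated)
Conditions: N2H4·H2O, AcOH (cat.), MeOH, 0 °C → rt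
Reagents that add atoms: none
Why: Wharton transposition: the epoxy hydrazone fragments with loss of N2 to the 10,11-alkene and the 12-alkoxide; the C12–O bond is not broken, so the alcohol is 12β.

Step 7
Reactants: 9 allylic alcohol; 10 2-[(tert-butyldimethylsilyl)oxy]acetic acid
Product: 11 O-TBS glycolate ester of 9
Conditions: DCC, DMAP (cat.), CH2Cl2, 0 °C → rt
Reagents that add atoms: none
Why: Steglich esterification of the only free hydroxyl; no stereocentre is touched.

Step 8
Reactants: 11 glycolate ester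
Product: 14 C8 carboxylic acid with 9-OTBS and the 11,12-alkene, via silyl ketene acetal 12 (not isolated), via trimethylsilyl ester 13 (not isolated)
Conditions: LiN(SiMe3)2 (1.3 equiv), Me3SiCl–Et3N, THF, −78 °C → rt; H2O/MeOH work-up
Reagents that add atoms: none
Why: Ireland–Claisen rearrangement: the C9–C10 bond forms on the β face from which the C12 oxygen leaves (sets C10, moves the alkene to C11=C12), and the Z-silyl ketene acetal reacting through the boat transition state (the chair would put the ketene acetal under the axial C15 methyl) sets C9.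

Step 9
Reactants: 14 carboxylic acid; 15 2-(trimethylsilyl)-1,3-thiazole
Product: 17 2-acylthiazole (C8 ketone), via acid chloride 16 (not isolated)
Conditions: 1-chloro-N,N,2-trimethylprop-1-en-1-amine, CH2Cl2, 0 °C; then 15, rt
Reagents that add atoms: none
Why: The Ghosez reagent gives the acid chloride under neutral conditions and the silylthiazole is ipso-acylated by it (Dondoni acylation), installing thiazole as a masked formyl group (C7); no stereocentre is touched.

Step 10
Reactants: 17 2-acylthiazole; 18 methyl propanoate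
Product: 19 aldol adduct (C8 tertiary alcohol; C17 methyl; C19 methyl ester)
Conditions: LiN(i-Pr)2, 18, THF–DMPU, −78 °C (Z-enolate); then 17, −78 °C; AcOH quench
Reagents that add atoms: none
Why: Aldol addition of the propanoate Z-enolate to the activated ketone: Felkin–Anh attack anti to the C9–OSi bond sets C8, and the closed chair with the bulky C9 branch equatorial sets C17, a centre that base can equilibrate after lactonization if the ratio is poor.

Step 11
Reactants: 19 aldol adduct
Product: 20 C2 aldehyde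
Conditions: PPTS, acetone–H2O, 50 °C
Reagents that add atoms: water, O
Why: Mild acid-catalysed acetal hydrolysis frees the non-enolizable C2 aldehyde while the silyl ether, acetate and tertiary alcohol survive; no stereocentre is touched.

Step 12
Reactants: 21 tert-butyldimethyl(prop-2-yn-1-yloxy)silane; 22 tributyl[(trimethylsilyl)ethynyl]stannane
Product: 23 (E)-alkenylstannane (tin cis to the alkynyl group)
Conditions: Pd2(dba)3 (2.5 mol %), N-[2-(diphenylphosphino)benzylidene]-2-phenylethylamine (10 mol %), THF, 50 °C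
Reagents that add atoms: none
Why: Palladium-catalysed alkynylstannylation (carbostannylation) adds the alkynyl group and tin syn across the terminal alkyne with tin on the terminal carbon, which fixes the geometry of the later C5=C6 bond.

Step 13
Reactants: 23 alkenylstannane
Product: 24 (E)-alkenyl iodide with silyl alkyne
Conditions: I2, CH2Cl2, 0 °C
Reagents that add atoms: iodine, II
Why: Iododestannylation is an ipso substitution that proceeds with retention of alkene geometry.

Step 14
Reactants: 24 alkenyl iodide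
Product: 25 (E)-iodo-enyne (C3–C6 and C16)
Conditions: K2CO3 (cat.), MeOH, rt
Reagents that add atoms: none
Why: Methanolysis cleaves only the C(sp)–Si bond (protodesilylation); the silyl ether and alkenyl iodide are untouched.

Step 15
Reactants: 20 C2 aldehyde; 25 iodo-enyne
Product: 29 2-acetate of the (3E,5E)-iodo-diene, via dienylzirconocene chloride 26 (not isolated), via dienyl(methyl)zinc 27 (not isolated), via zinc alkoxide 28 (not isolated)
Conditions: 25, Cp2Zr(H)Cl, CH2Cl2, rt; Me2Zn (3 equiv), toluene, −65 °C; 20, 0 °C; then Ac2O, 0 °C → rt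
Reagents that add atoms: acetic anhydride, CC(=O)OC(C)=O
Why: Hydrozirconation of the terminal alkyne (syn, zirconium terminal, hence 3E), transmetalation to zinc and 1,2-addition to the aldehyde (Wipf alkenylzinc addition) form C2–C3; Felkin–Anh approach with the C10 branch anti and the nucleophile passing the C15 methyl sets C2, and the zinc alkoxide is acetylated in the flask.

Step 16
Reactants: 29 iodo-diene acetate
Product: 32 α-hydroxy aldehyde (C7), via N-methylthiazolium triflate 30 (not isolated), via thiazolidine 31 (not isolated)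
Conditions: MeOTf, MeCN, rt; NaBH4, MeOH, 0 °C; AgNO3, MeCN–H2O, rt
Reagents that add atoms: water, O
Why: Dondoni unmasking (N-methylation, hydride reduction to the thiazolidine, silver-assisted hydrolysis) turns the thiazole into the C7 aldehyde under conditions that leave esters, silyl ethers and the alkenyl iodide alone.

Step 17
Reactants: 32 α-hydroxy aldehyde
Product: 34 ten-membered carbocycle fused to ring A plus γ-lactone (9,16-bis-OTBS), via ten-membered hydroxy ester 33 (not isolated)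
Conditions: CrCl2 (10 equiv), NiCl2 (0.1 equiv), DMSO–THF (3:1), 2 mM, slow addition, rt; aq. NH4Cl
Reagents that add atoms: none
Why: Nozaki–Hiyama–Kishi reaction: the alkenylchromium from the C6 iodide (geometry retained) adds to the C7 aldehyde to close the ten-membered ring, attacking the CrCl2-chelated α-hydroxy aldehyde from the face its C9-anchored tether can reach (sets C7), and the chromium alkoxide then acylates itself with the C19 methyl ester (5-exo-trig lactonization) to close the γ-lactone.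

Step 18
Reactants: 34 bis-silyl lactone
Product: 36 11,12-alkene tetraacetate, via 9,16-diol 35 (not isolated)
Conditions: HF·pyridine, pyridine–THF, 0 °C → rt; evaporate; Ac2O, pyridine, DMAP (cat.), CH2Cl2, rt
Reagents that add atoms: acetic anhydride, CC(=O)OC(C)=O
Why: Fluoride cleavage of both silyl ethers and acetylation of the secondary C9 and primary C16 hydroxyls; the hindered tertiary C8 hydroxyl is not acylated and no stereocentre is touched.

Step 19
Reactants: 36 11,12-alkene tetraacetate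
Product: 37 CNP0250433.1
Conditions: mCPBA (1.1 equiv), NaHCO3, CH2Cl2, 0 °C
Reagents that add atoms: 3-chloroperoxybenzoic acid, OOC(=O)c1cccc(Cl)c1
Why: Prilezhaev epoxidation selects the only electron-rich isolated alkene (the diene is deactivated by three allylic C–O bonds) and occurs on the α face, opposite the axial C15 methyl and the C9 branch, giving the 11α,12α-epoxide (sets C11 and C12).

**Compound list**

1 | (S)-(+)-carvone, (5S)-2-methyl-5-(prop-1-en-2-yl)cyclohex-2-en-1-one | CC1=CC[C@@H](CC1=O)C(C)=C | starting material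
2 | (6Z)-6-(hydroxymethylidene)-2-methyl-5-(prop-1-en-2-yl)cyclohex-2-en-1-one, ring stereocentre unchanged from 1 | O/C=C1\C(=O)C(C)=CC[C@@H]1C(C)=C | intermediate
3 | 1,3-dimethyl-2-oxo-6-(prop-1-en-2-yl)cyclohex-3-ene-1-carbaldehyde, 1-methyl (C15) trans to isopropenyl, formyl (C2) cis | O=C1C(C)=CC[C@H](C(C)=C)[C@]1(C)C=O | intermediate
4 | 6-(dimethoxymethyl)-2,6-dimethyl-5-(prop-1-en-2-yl)cyclohex-2-en-1-one, configuration as 3 | O=C1C(C)=CC[C@H](C(C)=C)[C@]1(C)C(OC)OC | intermediate
5 | 6-(dimethoxymethyl)-5-(1-hydroperoxy-1-methoxyethyl)-2,6-dimethylcyclohex-2-en-1-one, both epimers at the peroxy carbon | O=C1C(C)=CC[C@H](C(C)(OC)OO)[C@]1(C)C(OC)OC | intermediate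
6 | 5-acetoxy-6-(dimethoxymethyl)-2,6-dimethylcyclohex-2-en-1-one, acetoxy (14α, 14S) cis to CH(OMe)2 and trans to the 6-methyl | O=C1C(C)=CC[C@H](OC(C)=O)[C@]1(C)C(OC)OC | intermediate
7 | 2,3-epoxide of 6 on the face opposite to the acetoxy group (11β,12β-epoxy-10-ketone) | O=C1[C@@]2(C)O[C@H]2C[C@H](OC(C)=O)[C@]1(C)C(OC)OC | intermediate
8 | hydrazone of 7 | NN=C1[C@@]2(C)O[C@H]2C[C@H](OC(C)=O)[C@]1(C)C(OC)OC | intermediate
9 | 5-acetoxy-4-(dimethoxymethyl)-2,4-dimethylcyclohex-2-en-1-ol, OH (12β) cis to the 4-methyl and trans to the acetoxy group | C1=C(C)[C@@H](O)C[C@H](OC(C)=O)[C@]1(C)C(OC)OC | intermediate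
10 | 2-[(tert-butyldimethylsilyl)oxy]acetic acid | CC(C)(C)[Si](C)(C)OCC(=O)O | starting material
11 | 2-[(tert-butyldimethylsilyl)oxy]acetate ester of 9 at the 12β-oxygen | C1=C(C)[C@@H](OC(=O)CO[Si](C)(C)C(C)(C)C)C[C@H](OC(C)=O)[C@]1(C)C(OC)OC | intermediate
12 | (Z)-silyl ketene acetal of 11, OTBS cis to OSiMe3 | C1=C(C)[C@@H](O/C(O[Si](C)(C)C)=C/O[Si](C)(C)C(C)(C)C)C[C@H](OC(C)=O)[C@]1(C)C(OC)OC | intermediate
13 | trimethylsilyl ester of 14 | C[Si](C)(C)OC(=O)[C@@H](O[Si](C)(C)C(C)(C)C)[C@H]1C(C)=CC[C@H](OC(C)=O)[C@]1(C)C(OC)OC | intermediate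
14 | 2-[(tert-butyldimethylsilyl)oxy]-2-[5-acetoxy-6-(dimethoxymethyl)-2,6-dimethylcyclohex-2-en-1-yl]acetic acid, side chain 10β (cis to C15), C9, C10, C1 and C14 configured as in the target | OC(=O)[C@@H](O[Si](C)(C)C(C)(C)C)[C@H]1C(C)=CC[C@H](OC(C)=O)[C@]1(C)C(OC)OC | intermediate
15 | 2-(trimethylsilyl)-1,3-thiazole | C[Si](C)(C)c1nccs1 | starting material
16 | acid chloride of 14 | ClC(=O)[C@@H](O[Si](C)(C)C(C)(C)C)[C@H]1C(C)=CC[C@H](OC(C)=O)[C@]1(C)C(OC)OC | intermediate
17 | thiazol-2-yl ketone of 14 (C8 ketone, thiazole = masked C7) | O=C(c1nccs1)[C@@H](O[Si](C)(C)C(C)(C)C)[C@H]2C(C)=CC[C@H](OC(C)=O)[C@]2(C)C(OC)OC | intermediate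
18 | methyl propanoate | CCC(=O)OC | starting material
19 | methyl 3-hydroxy-2-methyl-3-(thiazol-2-yl)-4-silyloxy-4-(ring A)butanoate, C8, C9 and C17 configured as in the target, C2 as dimethyl acetal | COC(=O)[C@H](C)[C@@](c1nccs1)(O)[C@@H](O[Si](C)(C)C(C)(C)C)[C@H]2C(C)=CC[C@H](OC(C)=O)[C@]2(C)C(OC)OC | intermediate
20 | aldehyde from 19 (C2 formyl on C1) | COC(=O)[C@H](C)[C@@](c1nccs1)(O)[C@@H](O[Si](C)(C)C(C)(C)C)[C@H]2C(C)=CC[C@H](OC(C)=O)[C@]2(C)C=O | intermediate
21 | tert-butyldimethyl(prop-2-yn-1-yloxy)silane | C#CCO[Si](C)(C)C(C)(C)C | starting material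
22 | tributyl[(trimethylsilyl)ethynyl]stannane | CCCC[Sn](CCCC)(CCCC)C#C[Si](C)(C)C | starting material
23 | (E)-tert-butyldimethyl{[2-[(tributylstannyl)methylidene]-4-(trimethylsilyl)but-3-yn-1-yl]oxy}silane, tin cis to the alkynyl group | C[Si](C)(C)C#C/C(CO[Si](C)(C)C(C)(C)C)=C\[Sn](CCCC)(CCCC)CCCC | intermediate
24 | (E)-tert-butyl{[2-(iodomethylidene)-4-(trimethylsilyl)but-3-yn-1-yl]oxy}dimethylsilane | C[Si](C)(C)C#C/C(CO[Si](C)(C)C(C)(C)C)=C\I | intermediate
25 | (E)-tert-butyl{[2-(iodomethylidene)but-3-yn-1-yl]oxy}dimethylsilane, iodine cis to ethynyl | C#C/C(CO[Si](C)(C)C(C)(C)C)=C\I | intermediate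
26 | (1E,3E)-dienylzirconocene chloride from 25 | Cl[Zr](/C=C/C(CO[Si](C)(C)C(C)(C)C)=C\I)(C1C=CC=C1)C1C=CC=C1 | intermediate
27 | (1E,3E)-dienyl(methyl)zinc from 26 | C[Zn]/C=C/C(CO[Si](C)(C)C(C)(C)C)=C\I | intermediate
28 | methylzinc alkoxide of the C2 allylic alcohol | COC(=O)[C@H](C)[C@@](c1nccs1)(O)[C@@H](O[Si](C)(C)C(C)(C)C)[C@H]2C(C)=CC[C@H](OC(C)=O)[C@]2(C)[C@@H](O[Zn]C)/C=C/C(CO[Si](C)(C)C(C)(C)C)=C\I | intermediate
29 | acyclic (3E,5E)-6-iodo-diene with 2,14-diacetate, 9,16-bis-OTBS, 8-OH and 8-(thiazol-2-yl); C2 as in the target | COC(=O)[C@H](C)[C@@](c1nccs1)(O)[C@@H](O[Si](C)(C)C(C)(C)C)[C@H]2C(C)=CC[C@H](OC(C)=O)[C@]2(C)[C@@H](OC(C)=O)/C=C/C(CO[Si](C)(C)C(C)(C)C)=C\I | intermediate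
30 | N-methylthiazolium triflate of 29 | COC(=O)[C@H](C)[C@@](c1scc[n+]1C)(O)[C@@H](O[Si](C)(C)C(C)(C)C)[C@H]2C(C)=CC[C@H](OC(C)=O)[C@]2(C)[C@@H](OC(C)=O)/C=C/C(CO[Si](C)(C)C(C)(C)C)=C\I.[O-]S(=O)(=O)C(F)(F)F | intermediate
31 | 3-methylthiazolidin-2-yl analogue of 29, epimers at the thiazolidine carbon | COC(=O)[C@H](C)[C@@](C1SCCN1C)(O)[C@@H](O[Si](C)(C)C(C)(C)C)[C@H]2C(C)=CC[C@H](OC(C)=O)[C@]2(C)[C@@H](OC(C)=O)/C=C/C(CO[Si](C)(C)C(C)(C)C)=C\I | intermediate
32 | acyclic C7 aldehyde: 8-hydroxy-8-formyl, C19 methyl ester, (3E,5E)-6-iodo-diene, 2,14-diacetate, 9,16-bis-OTBS | COC(=O)[C@H](C)[C@@](C=O)(O)[C@@H](O[Si](C)(C)C(C)(C)C)[C@H]2C(C)=CC[C@H](OC(C)=O)[C@]2(C)[C@@H](OC(C)=O)/C=C/C(CO[Si](C)(C)C(C)(C)C)=C\I | intermediate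
33 | ten-membered 7,8-diol methyl ester (ring closed, lactone open), C7 as in the target | CC(C)(C)[Si](C)(C)OCC1=C/[C@H](O)[C@@](O)([C@@H](C)C(=O)OC)[C@@H](O[Si](C)(C)C(C)(C)C)[C@H]2C(C)=CC[C@H](OC(C)=O)[C@]2(C)[C@@H](OC(C)=O)\C=C\1 | intermediate
34 | 2,14-diacetoxy-9,16-bis(tert-butyldimethylsilyloxy)-8-hydroxybriara-3E,5E,11-trien-18,7-olide (briarane numbering), all centres as in the target | CC(C)(C)[Si](C)(C)OCC1=C/[C@@H]2OC(=O)[C@H](C)[C@@]2(O)[C@@H](O[Si](C)(C)C(C)(C)C)[C@H]2C(C)=CC[C@H](OC(C)=O)[C@]2(C)[C@@H](OC(C)=O)\C=C\1 | intermediate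
35 | 9,16-diol from 34 | OCC1=C/[C@@H]2OC(=O)[C@H](C)[C@@]2(O)[C@@H](O)[C@H]2C(C)=CC[C@H](OC(C)=O)[C@]2(C)[C@@H](OC(C)=O)\C=C\1 | intermediate
36 | 2,9,14,16-tetraacetoxy-8-hydroxybriara-3E,5E,11-trien-18,7-olide (11,12-deoxy target) | CC(=O)OCC1=C/[C@@H]2OC(=O)[C@H](C)[C@@]2(O)[C@@H](OC(C)=O)[C@H]2C(C)=CC[C@H](OC(C)=O)[C@]2(C)[C@@H](OC(C)=O)\C=C\1 | intermediate
37 | CNP0250433.1, the 11α,12α-epoxide of 36 | CC(=O)OCC1=C/[C@@H]2OC(=O)[C@H](C)[C@@]2(O)[C@@H](OC(C)=O)[C@H]2[C@]3(C)O[C@@H]3C[C@H](OC(C)=O)[C@]2(C)[C@@H](OC(C)=O)\C=C\1 | target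

**Step count**

Total: 19 steps. Longest linear sequence: 16 steps from (S)-carvone (steps 1–11 and 15–19); steps 12–14 prepare fragment 25.

**Three steps most likely to fail, with fallbacks**

Step 17 (ring closure to a strained ten-membered E,Z-diene; oligomers or no closure). The fallback sets out from 19 and closes the ring at C2–C3 instead, after the lactone exists. The thiazole of 19 is unmasked as in step 16, through N-methylthiazolium triflate F3 and thiazolidine F4, to α-hydroxy aldehyde F5. F5 is coupled intermolecularly with 25 (CrCl2, NiCl2 cat., DMSO); the alkenylchromium adds to C7 and the alkoxide lactonizes, passing through hydroxy ester F6 to enyne γ-lactone F7. Acetal hydrolysis (PPTS, acetone–H2O) gives enyne lactone aldehyde F8. Reductive ynal macrocyclization (Ni(cod)2, 1,3-bis(2,6-diisopropylphenyl)imidazol-2-ylidene, Et3SiH, THF, high dilution) joins C2 to the terminal alkyne carbon syn to hydride and gives the 3E-diene macrocycle 2-O-triethylsilyl ether F9. HF·pyridine gives 2,9,16-triol F10, and Ac2O/pyridine/DMAP comes back to the route at 36.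

Step 6 (hydrazone formation at a ketone flanked by two fully substituted carbons may stall). The fallback sets out from 7. Luche reduction (NaBH4, CeCl3·7H2O, MeOH) gives epoxy alcohol F1 as C10 epimers, and MsCl/Et3N gives epoxy mesylate F2. Cp2TiCl (from Cp2TiCl2 and Zn dust, THF) opens the epoxide by single-electron transfer at tertiary C11; the C11–titanium species then expels the C10 mesylate. This gives the 10,11-alkene with the 12β-oxygen intact and comes back to the route at 9.

Step 19 (epoxidation from the wrong face, or at the diene). The fallback sets out from 36. NBS in acetone–H2O at 0 °C forms the bromonium ion on the face a peracid would also take, and water opens it anti at tertiary C11 to give bromohydrin F11 (11α-OH, 12β-Br). DBU in CH2Cl2 then closes the epoxide by backside displacement of bromide, which delivers the α-epoxide and comes back to the route at 37.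

**Further compounds**

F1 | step 6 | epoxy alcohol from 7 (C10 epimers) | OC1[C@@]2(C)O[C@H]2C[C@H](OC(C)=O)[C@]1(C)C(OC)OC
F2 | step 6 | epoxy mesylate | CS(=O)(=O)OC1[C@@]2(C)O[C@H]2C[C@H](OC(C)=O)[C@]1(C)C(OC)OC
F3 | step 17 | N-methylthiazolium triflate of 19 | COC(=O)[C@H](C)[C@@](c1scc[n+]1C)(O)[C@@H](O[Si](C)(C)C(C)(C)C)[C@H]2C(C)=CC[C@H](OC(C)=O)[C@]2(C)C(OC)OC.[O-]S(=O)(=O)C(F)(F)F
F4 | step 17 | thiazolidine from F3 | COC(=O)[C@H](C)[C@@](C1SCCN1C)(O)[C@@H](O[Si](C)(C)C(C)(C)C)[C@H]2C(C)=CC[C@H](OC(C)=O)[C@]2(C)C(OC)OC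
F5 | step 17 | α-hydroxy aldehyde (C7) with C2 dimethyl acetal | COC(=O)[C@H](C)[C@@](C=O)(O)[C@@H](O[Si](C)(C)C(C)(C)C)[C@H]2C(C)=CC[C@H](OC(C)=O)[C@]2(C)C(OC)OC
F6 | step 17 | hydroxy ester from F5 and 25 | COC(=O)[C@H](C)[C@@]([C@@H](O)/C=C(CO[Si](C)(C)C(C)(C)C)\C#C)(O)[C@@H](O[Si](C)(C)C(C)(C)C)[C@H]2C(C)=CC[C@H](OC(C)=O)[C@]2(C)C(OC)OC
F7 | step 17 | enyne γ-lactone | C#C/C(CO[Si](C)(C)C(C)(C)C)=C\[C@@H]1OC(=O)[C@H](C)[C@@]1(O)[C@@H](O[Si](C)(C)C(C)(C)C)[C@H]2C(C)=CC[C@H](OC(C)=O)[C@]2(C)C(OC)OC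
F8 | step 17 | enyne lactone C2 aldehyde | C#C/C(CO[Si](C)(C)C(C)(C)C)=C\[C@@H]1OC(=O)[C@H](C)[C@@]1(O)[C@@H](O[Si](C)(C)C(C)(C)C)[C@H]2C(C)=CC[C@H](OC(C)=O)[C@]2(C)C=O
F9 | step 17 | macrocycle 2-O-triethylsilyl ether | CC(C)(C)[Si](C)(C)OCC1=C/[C@@H]2OC(=O)[C@H](C)[C@@]2(O)[C@@H](O[Si](C)(C)C(C)(C)C)[C@H]2C(C)=CC[C@H](OC(C)=O)[C@]2(C)[C@@H](O[Si](CC)(CC)CC)\C=C\1
F10 | step 17 | 2,9,16-triol | OCC1=C/[C@@H]2OC(=O)[C@H](C)[C@@]2(O)[C@@H](O)[C@H]2C(C)=CC[C@H](OC(C)=O)[C@]2(C)[C@@H](O)\C=C\1
F11 | step 19 | 12β-bromo-11α-hydroxy bromohydrin of 36 | CC(=O)OCC1=C/[C@@H]2OC(=O)[C@H](C)[C@@]2(O)[C@@H](OC(C)=O)[C@H]2[C@](C)(O)[C@@H](Br)C[C@H](OC(C)=O)[C@]2(C)[C@@H](OC(C)=O)\C=C\1
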